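**Assumption:** the SMILES carries no stereodescriptor and the molecule has no stereocentre (the 3,3′-axis is taken as not configurationally fixed), so the target is made exactly as drawn and no stereocontrol is needed.

**Retrosynthetic overview**
- Target ⇐ 5,5′,6,6′-tetrabromo-3,3′-bioxindole: twofold lactam C=O → C–Br exchange with POBr3, which also aromatises both pyrrole rings.
- Bis-oxindole ⇐ dimethyl 2,3-bis(4,5-dibromo-2-nitrophenyl)succinate: the key step closes both N1–C2 bonds at once, from the nitro groups onto the esters (new deoxygenative aza-Wittig lactamization).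
- Dinitro succinate ⇐ two molecules of methyl (4,5-dibromo-2-nitrophenyl)acetate by oxidative enolate homocoupling (C3–C3′ bond).
- Aryl acetate ⇐ 1,2-dibromo-4-fluoro-5-nitrobenzene + dimethyl malonate (SNAr, then Krapcho).
- Ring order: the two dibrominated benzene rings are bought; the two five-membered rings are formed last and together, after the C3–C3′ bond is in place.

**Route**

Step 1
Reactants: 1 1,2-dibromo-4-fluoro-5-nitrobenzene; 2 dimethyl malonate
Product: 4 methyl 2-(4,5-dibromo-2-nitrophenyl)acetate, via aryl malonate 3 (not isolated)
Conditions: K2CO3, DMSO, 60 °C; then AcOH, LiCl, H2O, 130 °C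
Reagents that add atoms: none
Why: SNAr displacement of the fluoride ortho to the nitro group by the malonate anion fixes the substitution pattern, and Krapcho dealkoxycarbonylation of the neutralised aryl malonate removes one ester; no stereocentre is formed.

Step 2
Reactants: 4 methyl 2-(4,5-dibromo-2-nitrophenyl)acetate (two molecules)
Product: 5 dimethyl 2,3-bis(4,5-dibromo-2-nitrophenyl)succinate (meso/rac mixture)
Conditions: LiN(SiMe3)2 (1.0 equiv), THF, −78 °C; then I2 (0.5 equiv), −78 to 0 °C
Reagents that add atoms: none
Why: Iodine-mediated oxidative homocoupling of the nitro-stabilised ester enolate (α-iodination then enolate displacement, or radical dimerization) forms the C3–C3′ bond; the diastereomer ratio is irrelevant because both centres become sp2 in step 4.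

Step 3
Reactants: 5 dimethyl 2,3-bis(4,5-dibromo-2-nitrophenyl)succinate
Product: 7 5,5′,6,6′-tetrabromo-3,3′-biindoline-2,2′-dione (meso/rac mixture), via bis-lactim ether 6 (not isolated)
Conditions: 1,2,2,3,4,4-hexamethylphosphetane 1-oxide (20 mol %), PhSiH3 (4 equiv), m-xylene, 120 °C; then 1 M HCl, THF, 40 °C
Reagents that add atoms: water, O
Why: Proposed new method: a deoxygenative double aza-Wittig lactamization in which the trivalent phosphetane (regenerated from its oxide by PhSiH3) strips both oxygens from each nitro group, a further equivalent captures the nitrene-level nitrogen as an iminophosphorane, and this closes onto the neighbouring ester carbonyl through a five-membered aza-Wittig transition state to the cyclic imidate while returning the phosphine oxide to the cycle (any aniline formed by over-reduction lactamises thermally to the same ring), after which dilute acid hydrolyses the lactim ether to the lactam; the closest known reaction types are the phosphetane-catalysed Cadogan-type reductive C–N cyclization of nitroarenes and the catalytic Staudinger/aza-Wittig cyclization of aryl azides, and no stereocentre needs control.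

Step 4
Reactants: 7 5,5′,6,6′-tetrabromo-3,3′-biindoline-2,2′-dione
Product: 8 2,2′,5,5′,6,6′-hexabromo-1H,1′H-3,3′-biindole
Conditions: POBr3 (5 equiv), 1,2-dichloroethane, 80 °C; then H2O
Reagents that add atoms: phosphoryl bromide, O=P(Br)(Br)Br
Why: Vilsmeier-type O-phosphorylation of each lactam, bromide addition–elimination to the 2-bromo-3H-indole and tautomerisation to the aromatic 2-bromoindole (the known oxindole to 2-bromoindole deoxybromination) install both C2–Br bonds and erase both C3 stereocentres.

**Compound list**
1 | 1,2-dibromo-4-fluoro-5-nitrobenzene | O=[N+]([O-])c1cc(Br)c(Br)cc1F | starting material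
2 | dimethyl malonate | COC(=O)CC(=O)OC | starting material
3 | dimethyl 2-(4,5-dibromo-2-nitrophenyl)malonate | COC(=O)C(C(=O)OC)c1cc(Br)c(Br)cc1[N+](=O)[O-] | intermediate
4 | methyl 2-(4,5-dibromo-2-nitrophenyl)acetate | COC(=O)Cc1cc(Br)c(Br)cc1[N+](=O)[O-] | intermediate
5 | dimethyl 2,3-bis(4,5-dibromo-2-nitrophenyl)succinate (meso/rac mixture) | COC(=O)C(c1cc(Br)c(Br)cc1[N+](=O)[O-])C(C(=O)OC)c1cc(Br)c(Br)cc1[N+](=O)[O-] | intermediate
6 | 5,5′,6,6′-tetrabromo-2,2′-dimethoxy-3H,3′H-3,3′-biindole (bis-lactim ether, tautomer of the 2-methoxy-1H-indole form) | COC1=Nc2cc(Br)c(Br)cc2C1C1C(OC)=Nc2cc(Br)c(Br)cc21 | intermediate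
7 | 5,5′,6,6′-tetrabromo-3,3′-biindoline-2,2′-dione (meso/rac mixture) | O=C1Nc2cc(Br)c(Br)cc2C1C1C(=O)Nc2cc(Br)c(Br)cc21 | intermediate
8 | 2,2′,5,5′,6,6′-hexabromo-1H,1′H-3,3′-biindole | Brc1cc2[nH]c(Br)c(-c3c(Br)[nH]c4cc(Br)c(Br)cc34)c2cc1Br | target

**Totals**
Total step count: 4. Longest linear sequence: 4.

**Three steps most likely to fail, with fallbacks**

Step 2 (oxidative homocoupling; risks are over-oxidation to the diaryl butenedioate or a sluggish coupling of the hindered enolate). The fallback replaces the oxidative coupling by a polar two-component alkylation and sets out from 4. Wohl–Ziegler bromination (NBS, AIBN, PhCF3, 80 °C) gives methyl 2-bromo-2-(4,5-dibromo-2-nitrophenyl)acetate F1. F1 then alkylates the enolate of a second equivalent of 4 (Cs2CO3, DMF, 0 °C) in an SN2 reaction, and the sequence comes back to the route at 5.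

Step 3 (the proposed new step; risks are azo/azoxy coupling between the two nitrogens, C–H insertion of the nitrene-level intermediate, or a slow ester aza-Wittig). The fallback uses only known chemistry and sets out from 5. Béchamp reduction (Fe powder, AcOH, 90 °C) gives dimethyl 2,3-bis(2-amino-4,5-dibromophenyl)succinate F2, which acylates itself on both nitrogens in the same hot acid. This replaces the phosphorus redox closure by reduction to the free dianiline followed by thermal aminolysis, and comes back to the route at 7.

Step 4 (double deoxybromination; risks are poor solubility of 7 and incomplete conversion of the second lactam). The fallback introduces bromine by electrophilic substitution instead of carbonyl exchange and sets out from 7. Borane reduction of the 3-monosubstituted lactams (BH3·THF, reflux, acidic work-up) gives 5,5′,6,6′-tetrabromo-1H,1′H-3,3′-biindole F3. Its free C2 positions are then brominated with NBS (2 equiv, THF, −78 to 0 °C), and the sequence comes back to the route at 8.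

**Further compounds**
F1 | step 2 | methyl 2-bromo-2-(4,5-dibromo-2-nitrophenyl)acetate | COC(=O)C(Br)c1cc(Br)c(Br)cc1[N+](=O)[O-]
F2 | step 3 | dimethyl 2,3-bis(2-amino-4,5-dibromophenyl)succinate | COC(=O)C(c1cc(Br)c(Br)cc1N)C(C(=O)OC)c1cc(Br)c(Br)cc1N
F3 | step 4 | 5,5′,6,6′-tetrabromo-1H,1′H-3,3′-biindole | Brc1cc2[nH]cc(-c3c[nH]c4cc(Br)c(Br)cc34)c2cc1Br
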